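**Strategy.** Each half of the target is a 1,4-naphthoquinone whose quinone ring has oxygen on C1, C2 and C4 and the bridge on C3, fused to a fully oxygenated benzenoid ring. Both quinone rings are therefore cut at C4–C3, C2–C1 and C1–C8a: C2/C3 come from an ynol ether, C1 from CO, C4 and the benzenoid ring from an aryl(methoxy)carbene of chromium. Because the two C3 atoms share one CH(CH3) carbon, a skipped bis-ynol ether, EtOC≡C–CH(CH3)–C≡COEt, reacts with two carbene complexes in a two-directional Dötz benzannulation that closes both rings and forms six C–C bonds at once. Oxidation and ether cleavage finish the synthesis.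

Key step: step 4

Remark on the chemistry (assumption): an electron-rich ynol ether is taken to insert with its nucleophilic, bridge-bearing carbon bonding to the carbene carbon, so the bis-naphthol of the key step is drawn with hydroxyl on C1, ethoxy on C2, the bridge on C3 and methoxy on C4. A structure with ethoxy next to the carbene-derived methoxy would not agree with the bonds C4–C3 and C2–C1, and both orientations give the same quinone on oxidation.

Remark on the materials (assumption): diethyl 3-methylglutarate is taken as a catalogue chemical.

No compound in the route has a stereocentre. The bridge carbon always carries two identical arms. The only stereo-elements are the C=C geometries of the enolate and the enol phosphate.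

**Step 1**
Reactants: 1 1,2,3,4-tetramethoxybenzene; 2 chromium hexacarbonyl, Cr(CO)6
Product: 5 pentacarbonyl[methoxy(2,3,4,5-tetramethoxyphenyl)carbene]chromium, via 2,3,4,5-tetramethoxyphenyllithium 3 (not isolated), via lithium aroylpentacarbonylchromate 4 (not isolated)
Conditions: n-BuLi, TMEDA, THF, 0 °C; Cr(CO)6, THF, 0 °C → rt; then Me3OBF4, CH2Cl2, 0 °C
Reagents that add atoms: trimethyloxonium tetrafluoroborate, C[O+](C)C.F[B-](F)(F)F
Why: Directed ortho-lithiation next to a methoxy group gives the only possible aryllithium of the symmetric arene, which adds to a CO ligand of Cr(CO)6, and O-methylation of the acylchromate completes a standard Fischer carbene complex synthesis.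

**Step 2**
Reactants: 6 diethyl 3-methylglutarate (diethyl 3-methylpentanedioate)
Product: 8 tetraethyl (1Z,4Z)-1,5-diethoxy-3-methylpenta-1,4-diene-1,5-diyl bis(phosphate), via dilithium bis-enolate 7 (not isolated)
Conditions: LiN(iPr)2 (2.2 equiv), THF–DMPU, −78 °C; ClP(O)(OEt)2 (2.4 equiv), −78 → 0 °C
Reagents that add atoms: diethyl chlorophosphate, CCOP(Cl)(=O)OCC
Why: Twofold kinetic enolisation of the 1,5-diester (only the two α-methylene groups are acidic, and a Dieckmann closure would need a four-membered ring) and O-phosphorylation of the ester enolates should give the bis(ketene acetal phosphate), with each phosphate cis to C3 as expected for enolates formed in THF–DMPU.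

**Step 3**
Reactants: 8 tetraethyl (1Z,4Z)-1,5-diethoxy-3-methylpenta-1,4-diene-1,5-diyl bis(phosphate)
Product: 9 1,5-diethoxy-3-methylpenta-1,4-diyne
Conditions: t-BuLi (2.1 equiv), THF, −100 → −78 °C; aq NH4Cl at −78 °C
Reagents that add atoms: none
Why: Base-induced β-elimination of enol phosphates to alkynes, here in its ketene acetal phosphate to 1-ethoxyalkyne form, removes the vinylic hydrogen anti to each phosphate; no propargylic leaving group beside an ynol ether is ever made, and the low temperature with near-stoichiometric base is meant to spare the doubly propargylic C3–H.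

**Step 4**
Reactants: 5 pentacarbonyl[methoxy(2,3,4,5-tetramethoxyphenyl)carbene]chromium (2.3 equiv); 9 1,5-diethoxy-3-methylpenta-1,4-diyne
Product: 11 3,3'-(ethane-1,1-diyl)bis(2-ethoxy-4,5,6,7,8-pentamethoxynaphthalen-1-ol), via bis(tricarbonylchromium) naphthol complex 10 (not isolated)
Conditions: 9 added slowly to 5, degassed THF, 50 °C, Ar; then MeCN, 40 °C, Ar; filtered under Ar and used crude
Reagents that add atoms: none
Why: Loss of one CO from 5 (eased by the ortho-methoxy group, which can chelate chromium) lets an alkyne of 9 coordinate and insert into the Cr=C bond with its bridge-bearing carbon bonding to the carbene carbon (C4–C3), the ethoxy-stabilised vinylcarbene takes up a CO ligand (C2–C1) to give a chromium-bound aryl-vinylketene, and ring closure and enolisation give the naphthol as its Cr(CO)3 complex before the sequence repeats on the second arm. The closest known reaction is the Dötz benzannulation of aryl(alkoxy)carbene chromium complexes with alkynes, including heteroatom-substituted alkynes and twofold reactions on diynes. Each new six-membered ring closes by a thermal 6π electrocyclisation of the vinylketene that forms C1–C8a at the only ortho carbon of the aryl group that carries hydrogen. No stereocentre is formed, since the bridge carbon carries two identical arms. The step needs chemoselectivity for CO insertion and six-ring closure over cyclobutenone, indene or furan formation, which the chromium methoxycarbene, the ether solvent and the moderate temperature favour, and the skipped spacing rules out an intramolecular two-alkyne annulation because that would need a four-membered ring. The orientation of the alkyne does not change the quinone obtained in step 5, and the orientation expected for an electron-rich alkyne keeps the new hydroxyl away from the second ynol ether arm.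

**Step 5**
Reactants: 11 3,3'-(ethane-1,1-diyl)bis(2-ethoxy-4,5,6,7,8-pentamethoxynaphthalen-1-ol)
Product: 12 3,3'-(ethane-1,1-diyl)bis(2-ethoxy-5,6,7,8-tetramethoxynaphthalene-1,4-dione)
Conditions: (NH4)2Ce(NO3)6 (5 equiv), MeCN–H2O, 0 °C, short reaction time
Reagents that add atoms: water, O
Why: Oxidative demethylation of a para-methoxynaphthol by tetravalent cerium (two-electron oxidation, attack of water at C4, loss of methanol) gives the 1,4-quinone; the free naphthol ring is far more easily oxidised than the tetramethoxy ring, and residual chromium carbonyl species are destroyed at the same time.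

**Step 6**
Reactants: 12 3,3'-(ethane-1,1-diyl)bis(2-ethoxy-5,6,7,8-tetramethoxynaphthalene-1,4-dione)
Product: 13 3,3'-(ethane-1,1-diyl)bis(2,5,6,7,8-pentahydroxynaphthalene-1,4-dione), which is ethylidene-3,3'-bis(2,6,7-trihydroxynaphthazarin)
Conditions: BBr3 (20 equiv), CH2Cl2, −78 °C → rt, Ar; then H2O, 0 °C
Reagents that add atoms: none
Why: Lewis-acid cleavage of alkyl aryl ethers with BBr3 (bromide attacks the O-alkyl carbon of the boron-complexed ether, helped at the peri positions by chelation to the quinone carbonyls) also dealkylates the vinylogous ester at C2; the quinone ring is fully substituted, so HBr cannot add, and the mild temperature is chosen to avoid acid-promoted cyclodehydration of the bis(hydroxyquinonyl)ethane.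

**Compound list**

1 | 1,2,3,4-tetramethoxybenzene | COc1ccc(OC)c(OC)c1OC | starting material
2 | chromium hexacarbonyl | [Cr].[C-]#[O+].[C-]#[O+].[C-]#[O+].[C-]#[O+].[C-]#[O+].[C-]#[O+] | starting material
3 | 2,3,4,5-tetramethoxyphenyllithium | [Li]c1cc(OC)c(OC)c(OC)c1OC | intermediate
4 | lithium pentacarbonyl(2,3,4,5-tetramethoxybenzoyl)chromate | [Li+].[O-]C(=[Cr])c1cc(OC)c(OC)c(OC)c1OC.[C-]#[O+].[C-]#[O+].[C-]#[O+].[C-]#[O+].[C-]#[O+] | intermediate
5 | pentacarbonyl[methoxy(2,3,4,5-tetramethoxyphenyl)carbene]chromium | COC(=[Cr])c1cc(OC)c(OC)c(OC)c1OC.[C-]#[O+].[C-]#[O+].[C-]#[O+].[C-]#[O+].[C-]#[O+] | intermediate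
6 | diethyl 3-methylglutarate | CCOC(=O)CC(C)CC(=O)OCC | starting material
7 | dilithium bis-enolate of 6 (each O–Li cis to C3 across its C=C) | CCO/C(O[Li])=C/C(C)/C=C(/OCC)O[Li] | intermediate
8 | tetraethyl (1Z,4Z)-1,5-diethoxy-3-methylpenta-1,4-diene-1,5-diyl bis(phosphate) | CCO/C(OP(=O)(OCC)OCC)=C/C(C)/C=C(/OCC)OP(=O)(OCC)OCC | intermediate
9 | 1,5-diethoxy-3-methylpenta-1,4-diyne | CCOC#CC(C)C#COCC | intermediate
10 | bis(tricarbonylchromium) complex of 11 (one Cr(CO)3 η6-bound to each naphthalene) | CC(c1c(OCC)c(O)c2c(OC)c(OC)c(OC)c(OC)c2c1OC)c1c(OCC)c(O)c2c(OC)c(OC)c(OC)c(OC)c2c1OC.[Cr].[Cr].[C-]#[O+].[C-]#[O+].[C-]#[O+].[C-]#[O+].[C-]#[O+].[C-]#[O+] | intermediate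
11 | 3,3'-(ethane-1,1-diyl)bis(2-ethoxy-4,5,6,7,8-pentamethoxynaphthalen-1-ol) | CC(c1c(OCC)c(O)c2c(OC)c(OC)c(OC)c(OC)c2c1OC)c1c(OCC)c(O)c2c(OC)c(OC)c(OC)c(OC)c2c1OC | intermediate
12 | 3,3'-(ethane-1,1-diyl)bis(2-ethoxy-5,6,7,8-tetramethoxynaphthalene-1,4-dione) | CC(C1=C(OCC)C(=O)c2c(OC)c(OC)c(OC)c(OC)c2C1=O)C1=C(OCC)C(=O)c2c(OC)c(OC)c(OC)c(OC)c2C1=O | intermediate
13 | ethylidene-3,3'-bis(2,6,7-trihydroxynaphthazarin) | CC(C1=C(O)C(=O)c2c(O)c(O)c(O)c(O)c2C1=O)C1=C(O)C(=O)c2c(O)c(O)c(O)c(O)c2C1=O | target

**Step count.** Total: 6 steps. Longest linear sequence: 5 steps (steps 2, 3, 4, 5, 6, from 6 to 13); the carbene arm adds one step and joins at step 4.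

**Steps most likely to fail**

Step 4. After alkyne insertion, the ethoxy-stabilised vinylcarbene may cyclise onto the aryl ring before it takes up CO (indene formation), or the vinylketene may close to a cyclobutenone. The second annulation may also stall beside the first, crowded naphthol–chromium unit, so that mono-annulated and non-carbonylated material accumulates. The fallback uses no carbene chemistry and makes the bridge last; it sets out from 1 and comes back to the route at 13. Compound 1 is fused with chloromaleic anhydride in an AlCl3–NaCl melt (about 180 °C, then dilute HCl), a twofold Friedel–Crafts acylation at the two free ring positions that also cleaves the methyl ethers, to give 2-chloro-5,6,7,8-tetrahydroxynaphthalene-1,4-dione F1. NaOMe in MeOH at reflux should exchange chloride for methoxide by addition–elimination to give 5,6,7,8-tetrahydroxy-2-methoxynaphthalene-1,4-dione F2. HBr in AcOH cleaves this last ether to 2,5,6,7,8-pentahydroxynaphthalene-1,4-dione F3. Two molecules of F3 and one of acetaldehyde in AcOH at 60 °C under Ar should then condense (Knoevenagel condensation at the free C3, then Michael addition of the second hydroxyquinone to the quinone methide) to give 13.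

Step 3. The base needed for the second elimination may also remove the doubly propargylic hydrogen at C3 of the product, so that propargyl–allenyl isomerisation scrambles the skipped diyne, or one enol phosphate may survive. The fallback needs only a monoalkyne and again forms the bridge by condensation; it sets out from 5 and comes back to the route at 13. Compound 5 and commercial ethoxyacetylene under the conditions of step 4 should give 2-ethoxy-4,5,6,7,8-pentamethoxynaphthalen-1-ol F4; here the electronic preference and the usual preference of terminal alkynes both place ethoxy next to the new hydroxyl. (NH4)2Ce(NO3)6 in MeCN–H2O oxidises F4 to 2-ethoxy-5,6,7,8-tetramethoxynaphthalene-1,4-dione F5. Aqueous NaOH in THF, then HCl, saponifies the vinylogous ester to 2-hydroxy-5,6,7,8-tetramethoxynaphthalene-1,4-dione F6. Two molecules of F6 and one of acetaldehyde in AcOH at 60 °C give 3,3'-(ethane-1,1-diyl)bis(2-hydroxy-5,6,7,8-tetramethoxynaphthalene-1,4-dione) F7. BBr3 under the conditions of step 6 then gives 13.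

Step 6. Ten ether cleavages must all go to completion on one molecule. Partly cleaved aryloxyboron species may precipitate and stop reacting, leaving mixed partial ethers, and the electron-rich polyphenol may be lost by air oxidation during a long work-up. The fallback cleaves the two kinds of ether in separate stages; it sets out from 12 and comes back to the route at 13. BCl3 in CH2Cl2 (−78 → 0 °C) should cleave only the four peri methoxy groups, through six-membered chelates with the quinone carbonyls, to give 3,3'-(ethane-1,1-diyl)bis(2-ethoxy-5,8-dihydroxy-6,7-dimethoxynaphthalene-1,4-dione) F8. In this naphthazarin every remaining alkoxy group sits on a quinonoid carbon in one tautomer or the other, so the six vinylogous esters should be cleaved by 48% HBr in AcOH at 90 °C under Ar to give 13.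

**Further compounds**

F1 | step 4 | 2-chloro-5,6,7,8-tetrahydroxynaphthalene-1,4-dione | ClC1=CC(=O)c2c(O)c(O)c(O)c(O)c2C1=O
F2 | step 4 | 5,6,7,8-tetrahydroxy-2-methoxynaphthalene-1,4-dione | COC1=CC(=O)c2c(O)c(O)c(O)c(O)c2C1=O
F3 | step 4 | 2,5,6,7,8-pentahydroxynaphthalene-1,4-dione | OC1=CC(=O)c2c(O)c(O)c(O)c(O)c2C1=O
F4 | step 3 | 2-ethoxy-4,5,6,7,8-pentamethoxynaphthalen-1-ol | CCOc1cc(OC)c2c(OC)c(OC)c(OC)c(OC)c2c1O
F5 | step 3 | 2-ethoxy-5,6,7,8-tetramethoxynaphthalene-1,4-dione | CCOC1=CC(=O)c2c(OC)c(OC)c(OC)c(OC)c2C1=O
F6 | step 3 | 2-hydroxy-5,6,7,8-tetramethoxynaphthalene-1,4-dione | OC1=CC(=O)c2c(OC)c(OC)c(OC)c(OC)c2C1=O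
F7 | step 3 | 3,3'-(ethane-1,1-diyl)bis(2-hydroxy-5,6,7,8-tetramethoxynaphthalene-1,4-dione) | CC(C1=C(O)C(=O)c2c(OC)c(OC)c(OC)c(OC)c2C1=O)C1=C(O)C(=O)c2c(OC)c(OC)c(OC)c(OC)c2C1=O
F8 | step 6 | 3,3'-(ethane-1,1-diyl)bis(2-ethoxy-5,8-dihydroxy-6,7-dimethoxynaphthalene-1,4-dione) | CC(C1=C(OCC)C(=O)c2c(O)c(OC)c(OC)c(O)c2C1=O)C1=C(OCC)C(=O)c2c(O)c(OC)c(OC)c(O)c2C1=O
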